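Ring A of the target is numbered C1 (C=O), C2 (OH), C3 (CH3), C4 (C=O), C5 (OH), C6 (nonadecenyl). Everything rests on disconnecting C1–C2: the C1–C6–C5–C4 chain, oxygenated at C1, C5 and C4 and alkylated at C6, maps onto a squarate-derived cyclobutenone, and C3–C2 is a methyl-bearing enol ether attached at C4. One thermal operation opens the four-membered ring to a dienylketene, which closes by 6π electrocyclisation to the hexasubstituted hydroquinone form of ring A with all six substituents in place. The precursor is a 4-hydroxycyclobutenone carrying the chain at C6, isopropoxy at C5 and a (Z)-1-methoxyprop-1-en-2-yl group at C4.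

Key step: step 9

Remark on the chemistry: metal alkoxides present before aqueous work-up are counted as the protonated compounds, and 13 is used as its commercial E/Z mixture because step 7 erases that geometry.

Step 1
Reactants: 1 tridecanedioic acid
Product: 2 tridecane-1,13-diol
Conditions: LiAlH4, THF, 0 °C → reflux; then H2O, 15% aq. NaOH
Reagents that add atoms: none
Why: Hydride reduction of both carboxylic acids by LiAlH4 should give the symmetrical primary diol, and no other functional group is present.

Step 2
Reactants: 2 tridecane-1,13-diol
Product: 3 13-bromotridecan-1-ol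
Conditions: 48% aq. HBr (1.1 equiv), toluene, reflux
Reagents that add atoms: hydrogen bromide, Br
Why: SN2 monobromination of a symmetrical diol in a two-phase mixture, in which the bromo alcohol passes into toluene and is largely protected from a second substitution; residual diol and dibromide are removed by chromatography.

Step 3
Reactants: 3 13-bromotridecan-1-ol; 4 hex-1-yne
Product: 6 nonadec-14-yn-1-ol, via hex-1-ynyllithium 5 (not isolated)
Conditions: 4 (2.5 equiv), n-BuLi (2.4 equiv), THF, −78 → 0 °C; DMPU; then 3, 0 °C → rt; H2O
Reagents that add atoms: none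
Why: One equivalent of acetylide deprotonates the hydroxyl and a second alkylates the primary bromide by SN2 (acetylide alkylation in a dipolar aprotic co-solvent), so no protecting group should be needed.

Step 4
Reactants: 6 nonadec-14-yn-1-ol
Product: 7 (E)-nonadec-14-en-1-ol
Conditions: Na, NH3(l)/THF, −33 °C; then NH4Cl
Reagents that add atoms: none
Why: Dissolving-metal reduction of the internal alkyne runs through the trans vinyl radical anion and should therefore set the E geometry of C14=C15, while the alkoxide and the isolated alkene formed are not reduced further.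

Step 5
Reactants: 7 (E)-nonadec-14-en-1-ol
Product: 8 (E)-19-bromononadec-5-ene
Conditions: CBr4, PPh3, CH2Cl2, 0 °C → rt
Reagents that add atoms: carbon tetrabromide, BrC(Br)(Br)Br
Why: Appel reaction, in which bromide displaces the alkoxyphosphonium group at the primary carbon under neutral conditions that leave the E alkene untouched.

Step 6
Reactants: 8 (E)-19-bromononadec-5-ene; 9 diisopropyl squarate
Product: 12 3-isopropoxy-4-[(E)-nonadec-14-enyl]cyclobut-3-ene-1,2-dione, via Grignard reagent 10 (not isolated), via squarate adduct 11 (not isolated)
Conditions: Mg, THF, 40 °C; then 9, THF, −78 °C; aq. NH4Cl; crude 11, 12 M HCl (cat.), CH2Cl2, rt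
Reagents that add atoms: water, O
Why: Grignard 1,2-addition to one squarate carbonyl at −78 °C should stop at the mono-adduct, and acid then ionises the tertiary allylic alcohol so that water adds at the distal alkoxy-bearing carbon and isopropanol is lost (allylic transposition and hydrolysis to the vinylogous ester dione).

Step 7
Reactants: 13 1-methoxyprop-1-ene (E/Z mixture)
Product: 15 (Z)-2-bromo-1-methoxyprop-1-ene, via 1,2-dibromo-1-methoxypropane 14 (not isolated)
Conditions: Br2, CH2Cl2, −78 °C; then i-Pr2NEt, −78 °C → reflux; fractional distillation
Reagents that add atoms: bromine, BrBr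
Why: Bromination–dehydrobromination: bromine adds across the enol ether and the labile α-bromo ether loses HBr through its oxocarbenium ion to give the β-bromo enol ether, whose Z isomer (bromine cis to methoxy) is expected to predominate and is freed from the E isomer by fractional distillation.

Step 8
Reactants: 12 3-isopropoxy-4-[(E)-nonadec-14-enyl]cyclobut-3-ene-1,2-dione; 15 (Z)-2-bromo-1-methoxyprop-1-ene
Product: 17 racemic 4-hydroxy-3-isopropoxy-4-[(Z)-1-methoxyprop-1-en-2-yl]-2-[(E)-nonadec-14-enyl]cyclobut-2-en-1-one, via alkenyllithium reagent 16 (not isolated)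
Conditions: 15 (1.3 equiv), t-BuLi (2.6 equiv), Et2O, −78 °C; then 12, THF, −78 °C; H2O, −78 → 0 °C; chromatography on Et3N-washed SiO2
Reagents that add atoms: none
Why: Bromine–lithium exchange with retention gives the alkenyllithium with lithium cis to methoxy (internally coordinated and not aligned for anti elimination), which adds 1,2 to the C2 carbonyl of 12 (C4 of ring A), the more electrophilic one because it is not the vinylogous ester carbonyl; the new carbinol centre forms as a racemate, which does not matter because step 9 erases it.

Step 9
Reactants: 17 racemic 4-hydroxy-3-isopropoxy-4-[(Z)-1-methoxyprop-1-en-2-yl]-2-[(E)-nonadec-14-enyl]cyclobut-2-en-1-one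
Product: 20 3-isopropoxy-6-methoxy-5-methyl-2-[(E)-nonadec-14-enyl]benzene-1,4-diol, via dienylketene 18 (not isolated), via cyclohexadienone 19 (not isolated)
Conditions: toluene (degassed), 110 °C, argon, base-washed glassware
Reagents that add atoms: none
Why: Heating triggers conrotatory 4π opening of the cyclobutenone at the C1–C4 bond (ring A numbering), and because the hydroxyl on C4 is a donor it rotates outward, so the alkenyl arm of dienylketene 18 ends up cis to the ketene. Thermal disrotatory 6π electrocyclisation then joins the ketene carbon C1 to the methoxy-bearing alkene carbon C2, which is the only new skeletal bond and closes the six-membered carbocycle ring A as dienone 19. Enolisation of 19 (the C2 hydrogen moves to the C1 oxygen) gives the aromatic hydroquinone 20, and this aromatisation makes the sequence irreversible. The closest known reaction type is the Moore rearrangement of squarate-derived 4-alkenyl-4-hydroxycyclobutenones to hydroquinones. No stereocentre is created: the racemic carbinol centre and the enol ether geometry of 17 both vanish, and the transient sp3 centre at C2 of 19 is lost on enolisation. The step needs only the outward rotation of the hydroxyl, which its donor character secures; the substituent pattern was fixed in step 8, the isolated E alkene should not react at 110 °C, and the inward methoxy group on the alkene terminus should be tolerated because the sp-hybridised ketene carbon makes small steric demands.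

Step 10
Reactants: 20 3-isopropoxy-6-methoxy-5-methyl-2-[(E)-nonadec-14-enyl]benzene-1,4-diol
Product: 21 2-isopropoxy-5-methoxy-6-methyl-3-[(E)-nonadec-14-enyl]cyclohexa-2,5-diene-1,4-dione
Conditions: Ag2O, Na2SO4, Et2O, rt
Reagents that add atoms: none
Why: Two-electron oxidation of the electron-rich hydroquinone to the para-quinone by Ag2O under neutral conditions, to which the chain alkene and both alkoxy groups are inert.

Step 11
Reactants: 21 2-isopropoxy-5-methoxy-6-methyl-3-[(E)-nonadec-14-enyl]cyclohexa-2,5-diene-1,4-dione
Product: 22 2,5-dihydroxy-3-methyl-6-[(E)-nonadec-14-enyl]cyclohexa-2,5-diene-1,4-dione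
Conditions: 2 M NaOH (aq), MeOH/THF, 50 °C, argon; then 2 M HCl, 0 °C
Reagents that add atoms: sodium hydroxide, [Na+].[OH-]
Why: Both alkoxy groups are vinylogous esters, so hydroxide should replace them by addition–elimination at C2 and C5 (vinylogous saponification) to give the stable dianion, which acid converts into the 2,5-dihydroxyquinone, while the unconjugated E alkene is inert to base.

Compound list
1 | tridecanedioic acid | OC(=O)CCCCCCCCCCCC(=O)O | starting material
2 | tridecane-1,13-diol | OCCCCCCCCCCCCCO | intermediate
3 | 13-bromotridecan-1-ol | OCCCCCCCCCCCCCBr | intermediate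
4 | hex-1-yne | CCCCC#C | starting material
5 | hex-1-ynyllithium | CCCCC#C[Li] | intermediate (not isolated)
6 | nonadec-14-yn-1-ol | CCCCC#CCCCCCCCCCCCCCO | intermediate
7 | (E)-nonadec-14-en-1-ol | CCCC/C=C/CCCCCCCCCCCCCO | intermediate
8 | (E)-19-bromononadec-5-ene | CCCC/C=C/CCCCCCCCCCCCCBr | intermediate
9 | diisopropyl squarate | CC(C)OC1=C(OC(C)C)C(=O)C1=O | starting material
10 | [(E)-nonadec-14-enyl]magnesium bromide | CCCC/C=C/CCCCCCCCCCCCC[Mg]Br | intermediate (not isolated)
11 | racemic 4-hydroxy-2,3-diisopropoxy-4-[(E)-nonadec-14-enyl]cyclobut-2-en-1-one | CCCC/C=C/CCCCCCCCCCCCCC1(O)C(OC(C)C)=C(OC(C)C)C1=O | intermediate (not isolated)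
12 | 3-isopropoxy-4-[(E)-nonadec-14-enyl]cyclobut-3-ene-1,2-dione | CCCC/C=C/CCCCCCCCCCCCCC1=C(OC(C)C)C(=O)C1=O | intermediate
13 | 1-methoxyprop-1-ene (E/Z mixture) | COC=CC | starting material
14 | 1,2-dibromo-1-methoxypropane (diastereomer mixture) | COC(Br)C(C)Br | intermediate (not isolated)
15 | (Z)-2-bromo-1-methoxyprop-1-ene (bromine cis to methoxy) | CO/C=C(/C)Br | intermediate
16 | [(E)-1-methoxyprop-1-en-2-yl]lithium (lithium cis to methoxy) | CO/C=C(/C)[Li] | intermediate (not isolated)
17 | racemic 4-hydroxy-3-isopropoxy-4-[(Z)-1-methoxyprop-1-en-2-yl]-2-[(E)-nonadec-14-enyl]cyclobut-2-en-1-one | CCCC/C=C/CCCCCCCCCCCCCC1=C(OC(C)C)C(O)(/C(C)=C\OC)C1=O | intermediate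
18 | (3Z,5Z)-4-hydroxy-3-isopropoxy-6-methoxy-5-methyl-2-[(E)-nonadec-14-enyl]hexa-1,3,5-trien-1-one | CCCC/C=C/CCCCCCCCCCCCCC(=C=O)/C(OC(C)C)=C(O)\C(C)=C/OC | intermediate (not isolated)
19 | racemic 4-hydroxy-3-isopropoxy-6-methoxy-5-methyl-2-[(E)-nonadec-14-enyl]cyclohexa-2,4-dien-1-one | CCCC/C=C/CCCCCCCCCCCCCC1=C(OC(C)C)C(O)=C(C)C(OC)C1=O | intermediate (not isolated)
20 | 3-isopropoxy-6-methoxy-5-methyl-2-[(E)-nonadec-14-enyl]benzene-1,4-diol | CCCC/C=C/CCCCCCCCCCCCCc1c(O)c(OC)c(C)c(O)c1OC(C)C | intermediate
21 | 2-isopropoxy-5-methoxy-6-methyl-3-[(E)-nonadec-14-enyl]cyclohexa-2,5-diene-1,4-dione | CCCC/C=C/CCCCCCCCCCCCCC1=C(OC(C)C)C(=O)C(C)=C(OC)C1=O | intermediate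
22 | 2,5-dihydroxy-3-methyl-6-[(E)-nonadec-14-enyl]cyclohexa-2,5-diene-1,4-dione | CCCC/C=C/CCCCCCCCCCCCCC1=C(O)C(=O)C(C)=C(O)C1=O | target

Total step count: 11. Longest linear sequence: 10 steps (steps 1–6 and 8–11); step 7 is a one-step side branch.

Steps most likely to fail

Step 8. The alkenyllithium may fragment by β-elimination of lithium methoxide. This should be fast for any reagent that stems from residual E bromide and possible for 16 itself on warming. The propyne released would be deprotonated and the resulting alkynyllithium would compete for 12. Fallback: setting out from 15, the bromine–lithium exchange is run as before but the organolithium is trapped with Bu3SnCl to give tributyl[(Z)-1-methoxyprop-1-en-2-yl]stannane F1, a storable compound that can be separated from alkynylstannane impurities by distillation or chromatography on basic alumina. Tin–lithium exchange of F1 with n-BuLi in THF at −78 °C then regenerates 16 free of alkynyllithium and tert-butyl residues, and its addition to 12 comes back to the route at 17.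

Step 9. The tertiary, doubly allylic carbinol may ionise (assisted by the enol ether) and undergo allylic transposition before the ring opens, or the ketene may be diverted while closure is slowed by the inward methoxy group. Fallback: setting out from 12, the lithium alkoxide formed with 16 is quenched at −78 °C with Me3SiCl instead of water to give racemic 3-isopropoxy-4-[(Z)-1-methoxyprop-1-en-2-yl]-2-[(E)-nonadec-14-enyl]-4-(trimethylsilyloxy)cyclobut-2-en-1-one F2, which cannot ionise as easily and whose silyloxy group is still a donor that rotates outward. Heating F2 in toluene should give the monosilylated hydroquinone 3-isopropoxy-6-methoxy-5-methyl-2-[(E)-nonadec-14-enyl]-4-(trimethylsilyloxy)phenol F3, and K2CO3 in MeOH under argon removes the silyl group, coming back to the route at 20.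

Step 11. Once the first vinylogous ester has been hydrolysed to an anionic vinylogous carboxylate, the second may resist hydroxide, and prolonged exposure to base may degrade the hydroxyquinone ring. Fallback: setting out from 21, BCl3 in CH2Cl2 (−78 → 0 °C) cleaves both O–alkyl bonds by carbonyl coordination and chloride attack at the isopropyl and methyl carbons, so the quinone never meets hydroxide. Aqueous work-up of the boron chelate comes back to the route at 22, and no compound outside the compound list is formed (F0).

Further compounds
F1 | step 8 | tributyl[(Z)-1-methoxyprop-1-en-2-yl]stannane | CO/C=C(/C)[Sn](CCCC)(CCCC)CCCC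
F2 | step 9 | racemic 3-isopropoxy-4-[(Z)-1-methoxyprop-1-en-2-yl]-2-[(E)-nonadec-14-enyl]-4-(trimethylsilyloxy)cyclobut-2-en-1-one | CCCC/C=C/CCCCCCCCCCCCCC1=C(OC(C)C)C(O[Si](C)(C)C)(/C(C)=C\OC)C1=O
F3 | step 9 | 3-isopropoxy-6-methoxy-5-methyl-2-[(E)-nonadec-14-enyl]-4-(trimethylsilyloxy)phenol | CCCC/C=C/CCCCCCCCCCCCCc1c(O)c(OC)c(C)c(O[Si](C)(C)C)c1OC(C)C
F0 | step 11 | none | none
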